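**Retrosynthetic overview**
1. Endgame: the disulfate comes from its hepta-PMB-protected disodium salt by hydrogenolysis. The sulfates go onto O2 of rings A and C, the only two oxygens that carried silicon instead of PMB.
2. Key disconnection: the C4–O bonds of rings A and C. In the bis-silyl penta-PMB terphenyl, C4–H of each outer ring (para to the biaryl bond) is the only aromatic C–H whose two neighbours (C3, C5) both bear hydrogen. A sterically governed iridium borylation followed by oxidation therefore places oxygen there.
3. O2 and O6 of each outer ring are told apart before that ring is aromatic. In the 2-aryl-cyclohexane-1,3-dione the two oxygens are equivalent; one is fixed as a PMB enol ether (future O6). The remaining carbonyl becomes the phenol on dehydrogenation (future O2) and is silylated.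
4. The two ring B–C1 bonds come from a twofold palladium-catalysed α-arylation of cyclohexane-1,3-dione with 2,4-dibromophloroglucinol tris-PMB ether.
5. Ring order: no ring is built. Ring B is bought as phloroglucinol and rings A and C as cyclohexane-1,3-dione; the outer rings are attached, desymmetrised, aromatised and only then oxygenated at C4.

Key step: step 7

Numbering and abbreviations: in each outer ring C1 is bonded to ring B, C2 bears the oxygen that ends as sulfate, C6 bears the other ortho oxygen, and C4 is para to C1. PMB = 4-methoxybenzyl; TIPS = triisopropylsilyl; pin = pinacolato; dtbpy = 4,4'-di-tert-butyl-2,2'-bipyridine; cod = cycloocta-1,5-diene.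
Assumption 1: the target is drawn without axial descriptors, so the two hindered ring B–outer ring axes are not controlled. From the enol ether stage on, atropisomeric forms are carried on together, since all have the same constitution.
Assumption 2: aryl sulfate monoesters are handled as sodium salts, and the acid form drawn for the target is released only in the last operation.

**Step 1**
Reactants: 1 phloroglucinol; 2 4-methoxybenzyl chloride
Product: 3 1,3,5-tris(4-methoxybenzyloxy)benzene
Conditions: 2 (3.3 equiv), K2CO3 (4 equiv), DMF, 60 °C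
Reagents that add atoms: 4-methoxybenzyl chloride (2), COc1ccc(CCl)cc1
Why: Threefold Williamson ether synthesis; carbonate in a dipolar aprotic solvent steers the ambident phloroglucinol anion to oxygen, and C-benzylated material can be removed by crystallisation at this cheap stage.

**Step 2**
Reactants: 3 1,3,5-tris(4-methoxybenzyloxy)benzene
Product: 4 2,4-dibromo-1,3,5-tris(4-methoxybenzyloxy)benzene
Conditions: NBS (2.0 equiv), CH2Cl2, −20 to 0 °C, dark
Reagents that add atoms: N-bromosuccinimide, O=C1CCC(=O)N1Br
Why: Electrophilic aromatic bromination; each ring B C–H is activated by two ortho and one para alkoxy group and should outrun the singly activated PMB rings, while the exact charge of two equivalents stops at the dibromide.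

**Step 3**
Reactants: 4 2,4-dibromo-1,3,5-tris(4-methoxybenzyloxy)benzene; 5 cyclohexane-1,3-dione
Product: 6 2,2'-[2,4,6-tris(4-methoxybenzyloxy)benzene-1,3-diyl]bis(3-hydroxycyclohex-2-en-1-one) (bis-dione drawn as its enol)
Conditions: 5 (3 equiv), Pd2(dba)3 (5 mol %), XPhos (20 mol %), K3PO4 (6 equiv), 1,4-dioxane, 100 °C; work-up at pH 5
Reagents that add atoms: cyclohexane-1,3-dione (5), O=C1CCCC(=O)C1
Why: Palladium-catalysed α-arylation of a cyclic 1,3-diketone enolate, a reaction type established for di-ortho-substituted aryl bromides; the bulky biaryl phosphine drives C–C reductive elimination, a carboxylate-free palladium source disfavours C–H palladation of the neighbouring PMB rings, and each product is protected from further arylation as its hindered stabilised enolate.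

**Step 4**
Reactants: 6 bis-dione; 2 4-methoxybenzyl chloride
Product: 7 2,2'-[2,4,6-tris(4-methoxybenzyloxy)benzene-1,3-diyl]bis[3-(4-methoxybenzyloxy)cyclohex-2-en-1-one]
Conditions: 2 (2.5 equiv), K2CO3 (3 equiv), DMF, 40 °C
Reagents that add atoms: 4-methoxybenzyl chloride (2), COc1ccc(CCl)cc1
Why: Williamson-type O-alkylation of a vinylogous acid; C2 of each enolate is shielded by the di-ortho-substituted ring B so the halide is taken up at oxygen, and because the two oxygens of a dione are equivalent either one gives the same mono enol ether, which is where future O6 (ether) and future O2 (carbonyl) become different.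

**Step 5**
Reactants: 7 bis(PMB enol ether)
Product: 9 terphenyl bis-phenol whose 2,4,6-tris(4-methoxybenzyloxy)benzene-1,3-diyl ring B bears two 2-hydroxy-6-(4-methoxybenzyloxy)phenyl rings, via bis(trimethylsilyl dienol ether) 8 (not isolated)
Conditions: LiN(iPr)2 (3 equiv), THF, −78 °C; Me3SiCl (4 equiv), −78 to 0 °C; solvent switch; Pd(OAc)2 (2.2 equiv), CH3CN–CH2Cl2, rt
Reagents that add atoms: chlorotrimethylsilane, C[Si](C)(C)Cl (its atoms stay in 8 only)
Why: Kinetic α'-deprotonation of the vinylogous ester (Stork–Danheiser regiochemistry), O-silylation and Saegusa–Ito dehydrogenation give the cross-conjugated dienone, which tautomerises at once to the phenol, under neutral room-temperature conditions that spare the acid-labile PMB ethers.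

**Step 6**
Reactants: 9 terphenyl bis-phenol
Product: 10 bis-TIPS ether of 9 with outer rings 2-(triisopropylsilyloxy)-6-(4-methoxybenzyloxy)phenyl
Conditions: iPr3SiOTf (3 equiv), 2,6-lutidine (4 equiv), CH2Cl2, 0 °C to rt
Reagents that add atoms: triisopropylsilyl trifluoromethanesulfonate, CC(C)[Si](OS(=O)(=O)C(F)(F)F)(C(C)C)C(C)C
Why: Silylation of a hindered phenol with a silyl triflate and a non-nucleophilic base; the TIPS group marks the sulfate site, shields C3–H and is sturdy enough for the perborate and carbonate steps ahead.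

**Step 7**
Reactants: 10 bis-TIPS penta-PMB terphenyl
Product: 12 the same terphenyl with a free hydroxyl on C4 of ring A and of ring C, via bis(pinacol boronate) 11 (not isolated)
Conditions: [Ir(OCH3)(cod)]2 (5 mol %), dtbpy (10 mol %), B2pin2 (2.5 equiv), THF, 60 °C; then NaBO3·4H2O (8 equiv), THF–H2O, rt
Reagents that add atoms: bis(pinacolato)diboron, CC1(C)OB(OC1(C)C)B1OC(C)(C)C(C)(C)O1 (its atoms stay in 11 only); sodium perborate, [Na+].[O-]OB=O
Why: The dtbpy-ligated iridium tris(boryl) complex (trivalent iridium) formed in the flask cleaves an aromatic C–H bond by oxidative addition to a crowded pentavalent iridium species and releases the aryl boronate by C–B reductive elimination, so its rate falls steeply with any ortho substituent. The closest known reaction type is the sterically controlled iridium-catalysed C–H borylation of 1,2,3-trisubstituted arenes at C5, run in one pot with oxidation of the boronate to the phenol. The step closes no ring and sets no stereocentre; it makes the C4–B and then the C4–O bond on ring A and on ring C. The selectivity needed is C4–H of the outer rings over every other aromatic C–H, and 10 secures it because C3–H sits next to OTIPS, C5–H next to OPMB, the lone ring B hydrogen between two OPMB groups, and every hydrogen of the para-disubstituted PMB rings next to OCH3 or CH2O. The hydrogens beside OCH3 are the next most reactive, which is why B2pin2 is kept near the amount needed and the temperature moderate. Perborate delivers hydroperoxide to boron and the aryl group shifts from boron to oxygen at the same carbon, under conditions mild enough for the silyl and PMB ethers.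

**Step 8**
Reactants: 12 terphenyl with free C4 hydroxyls; 2 4-methoxybenzyl chloride
Product: 13 hepta-PMB bis-TIPS terphenyl with outer rings 2-(triisopropylsilyloxy)-4,6-bis(4-methoxybenzyloxy)phenyl
Conditions: 2 (2.5 equiv), K2CO3 (3 equiv), DMF, rt
Reagents that add atoms: 4-methoxybenzyl chloride (2), COc1ccc(CCl)cc1
Why: Williamson ether synthesis on the two unhindered phenols; aryl TIPS ethers hold under carbonate at room temperature, and no neighbouring free hydroxyl is present to which silicon could migrate.

**Step 9**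
Reactants: 13 hepta-PMB bis-TIPS terphenyl
Product: 14 hepta-PMB terphenyl with free O2–H on rings A and C
Conditions: Bu4NF (2.4 equiv), AcOH (2.4 equiv), THF, 0 °C
Reagents that add atoms: none
Why: Fluoride-induced cleavage of aryl silyl ethers driven by the Si–F bond; the acetic acid buffer keeps the electron-rich phenols protonated, and the PMB ethers are inert.

**Step 10**
Reactants: 14 hepta-PMB terphenyl diol
Product: 15 disodium salt of the bis(hydrogen sulfate) of 14
Conditions: SO3·pyridine (8 equiv), pyridine, 40 °C; then aq NaHCO3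
Reagents that add atoms: sulfur trioxide–pyridine complex, [O-]S(=O)(=O)[n+]1ccccc1; sodium hydrogen carbonate, [Na+].OC([O-])=O
Why: O-sulfation of phenols with an amine–SO3 complex; the two O2 hydroxyls are the only free ones, the mild reagent and temperature should avoid ring sulfonation, and exchange to sodium gives a storable salt.

**Step 11**
Reactants: 15 hepta-PMB disulfate disodium salt
Product: 17 target CNP0320583.0 in the acid form, via disodium salt of the target 16 (not isolated)
Conditions: H2 (1 atm), 10% Pd/C, THF–CH3OH–H2O, rt; filtration under argon; then aq HCl (2.0 equiv), 0 °C, Sephadex LH-20 (CH3OH)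
Reagents that add atoms: none
Why: Catalytic hydrogenolysis of seven benzylic aryl ether C–O bonds in neutral medium, to which aryl sulfate salts are inert, followed by brief cold protonation of the two sulfate anions.

**Compound list**
1 | phloroglucinol | Oc1cc(O)cc(O)c1 | starting material
2 | 4-methoxybenzyl chloride | COc1ccc(CCl)cc1 | starting material
3 | 1,3,5-tris(4-methoxybenzyloxy)benzene | COc1ccc(COc2cc(OCc3ccc(OC)cc3)cc(OCc3ccc(OC)cc3)c2)cc1 | intermediate
4 | 2,4-dibromo-1,3,5-tris(4-methoxybenzyloxy)benzene | COc1ccc(COc2cc(OCc3ccc(OC)cc3)c(Br)c(OCc3ccc(OC)cc3)c2Br)cc1 | intermediate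
5 | cyclohexane-1,3-dione | O=C1CCCC(=O)C1 | starting material
6 | ring B tris-PMB ether bearing two cyclohexane-1,3-dion-2-yl groups (enol form) | COc1ccc(COc2cc(OCc3ccc(OC)cc3)c(C3=C(O)CCCC3=O)c(OCc3ccc(OC)cc3)c2C2=C(O)CCCC2=O)cc1 | intermediate
7 | bis(PMB enol ether) of 6 | COc1ccc(COc2cc(OCc3ccc(OC)cc3)c(C3=C(OCc4ccc(OC)cc4)CCCC3=O)c(OCc3ccc(OC)cc3)c2C2=C(OCc3ccc(OC)cc3)CCCC2=O)cc1 | intermediate
8 | bis(trimethylsilyl dienol ether) of 7 | COc1ccc(COc2cc(OCc3ccc(OC)cc3)c(C3=C(OCc4ccc(OC)cc4)CCC=C3O[Si](C)(C)C)c(OCc3ccc(OC)cc3)c2C2=C(OCc3ccc(OC)cc3)CCC=C2O[Si](C)(C)C)cc1 | intermediate (not isolated)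
9 | penta-PMB terphenyl with free O2–H on rings A and C | COc1ccc(COc2cc(OCc3ccc(OC)cc3)c(-c3c(O)cccc3OCc3ccc(OC)cc3)c(OCc3ccc(OC)cc3)c2-c2c(O)cccc2OCc2ccc(OC)cc2)cc1 | intermediate
10 | bis-TIPS penta-PMB terphenyl (key-step precursor) | COc1ccc(COc2cc(OCc3ccc(OC)cc3)c(-c3c(O[Si](C(C)C)(C(C)C)C(C)C)cccc3OCc3ccc(OC)cc3)c(OCc3ccc(OC)cc3)c2-c2c(O[Si](C(C)C)(C(C)C)C(C)C)cccc2OCc2ccc(OC)cc2)cc1 | intermediate
11 | 10 with Bpin on C4 of rings A and C | COc1ccc(COc2cc(OCc3ccc(OC)cc3)c(-c3c(O[Si](C(C)C)(C(C)C)C(C)C)cc(B4OC(C)(C)C(C)(C)O4)cc3OCc3ccc(OC)cc3)c(OCc3ccc(OC)cc3)c2-c2c(O[Si](C(C)C)(C(C)C)C(C)C)cc(B3OC(C)(C)C(C)(C)O3)cc2OCc2ccc(OC)cc2)cc1 | intermediate (not isolated)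
12 | 10 with OH on C4 of rings A and C (key-step product) | COc1ccc(COc2cc(OCc3ccc(OC)cc3)c(-c3c(O[Si](C(C)C)(C(C)C)C(C)C)cc(O)cc3OCc3ccc(OC)cc3)c(OCc3ccc(OC)cc3)c2-c2c(O[Si](C(C)C)(C(C)C)C(C)C)cc(O)cc2OCc2ccc(OC)cc2)cc1 | intermediate
13 | hepta-PMB bis-TIPS terphenyl | COc1ccc(COc2cc(OCc3ccc(OC)cc3)c(-c3c(O[Si](C(C)C)(C(C)C)C(C)C)cc(OCc4ccc(OC)cc4)cc3OCc3ccc(OC)cc3)c(OCc3ccc(OC)cc3)c2-c2c(O[Si](C(C)C)(C(C)C)C(C)C)cc(OCc3ccc(OC)cc3)cc2OCc2ccc(OC)cc2)cc1 | intermediate
14 | hepta-PMB terphenyl with free O2–H on rings A and C | COc1ccc(COc2cc(OCc3ccc(OC)cc3)c(-c3c(O)cc(OCc4ccc(OC)cc4)cc3OCc3ccc(OC)cc3)c(OCc3ccc(OC)cc3)c2-c2c(O)cc(OCc3ccc(OC)cc3)cc2OCc2ccc(OC)cc2)cc1 | intermediate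
15 | hepta-PMB terphenyl O2,O2-disulfate, disodium salt | COc1ccc(COc2cc(OCc3ccc(OC)cc3)c(-c3c(OS(=O)(=O)[O-])cc(OCc4ccc(OC)cc4)cc3OCc3ccc(OC)cc3)c(OCc3ccc(OC)cc3)c2-c2c(OS(=O)(=O)[O-])cc(OCc3ccc(OC)cc3)cc2OCc2ccc(OC)cc2)cc1.[Na+].[Na+] | intermediate
16 | disodium salt of the target | [Na+].[Na+].[O-]S(=O)(=O)Oc1cc(O)cc(O)c1-c1c(O)cc(O)c(-c2c(O)cc(O)cc2OS(=O)(=O)[O-])c1O | intermediate (not isolated)
17 | CNP0320583.0 | O=S(=O)(O)Oc1cc(O)cc(O)c1-c1c(O)cc(O)c(-c2c(O)cc(O)cc2OS(=O)(=O)O)c1O | target

**Totals**
Total step count: 11. Longest linear sequence: 11 steps (1 to 17).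

**Steps most likely to fail**

1. Step 7. Boryl transfer may leak to the C–H bonds beside the methoxy groups of the five PMB rings (ten such sites against two wanted ones), or the catalyst may die after only one outer ring has reacted. Stray boryl groups on PMB rings end on fragments that the final hydrogenolysis removes, but they would burden every purification.
   - Fallback (from 3, using 4, back at 13): the para oxygens are brought in with outer rings cut from phloroglucinol instead of being made by C–H oxidation.
   - One PMB group of 3 is removed with NaSEt in DMF at 120 °C, where the phenoxide formed resists a second cleavage. This gives 3,5-bis(4-methoxybenzyloxy)phenol F1.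
   - Amine-mediated ortho-bromination (NBS, catalytic iPr2NH, CH2Cl2, −78 °C) gives 2-bromo-3,5-bis(4-methoxybenzyloxy)phenol F2, whose free hydroxyl marks the sulfate site.
   - iPr3SiOTf and 2,6-lutidine give its TIPS ether F3.
   - Miyaura-type borylation (HBpin, PdCl2(CH3CN)2, SPhos, Et3N, dioxane, 80 °C) gives the aryl pinacol boronate F4.
   - A twofold Suzuki–Miyaura coupling of F4 with dibromide 4 (Pd2(dba)3, SPhos, K3PO4, toluene, 100 °C) gives 13.
   - The price is two tetra-ortho-substituted biaryl couplings.

2. Step 3. Slow C–C reductive elimination at the hindered aryl palladium enolate leaves time for hydrodebromination. It also leaves time for palladium to attack an ortho C–H of a neighbouring PMB ring, and the reaction may stall after the first coupling.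
   - Fallback (from 3 and 5, back at 7): ring B acts as the nucleophile it is by nature and the dione as a carbenoid electrophile.
   - Regitz diazo transfer to 5 (4-acetamidobenzenesulfonyl azide, Et3N, CH3CN) gives 2-diazocyclohexane-1,3-dione F5.
   - Slow addition of F5 to an excess of 3 with Rh2(OAc)4 in refluxing fluorobenzene should give, by carbenoid aromatic substitution, 2-[2,4,6-tris(4-methoxybenzyloxy)phenyl]cyclohexane-1,3-dione F6.
   - The enol of F6 is capped at once with 2 and K2CO3 to the mono PMB enol ether F7, because a free enol O–H would intercept the next carbenoid.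
   - A second Rh2(OAc)4-catalysed reaction with F5 gives the mixed enol ether–dione F8, and a last O-alkylation with 2 gives 7.

3. Step 5. Incomplete twofold enolisation, or protodesilylation of a dienol ether before palladium is taken up, would return the enone on one side and leave half-aromatised material.
   - Fallback (from 7, back at 9): selenoxide syn-elimination replaces palladium β-hydride elimination.
   - The bis-enolate (LiN(iPr)2, THF, −78 °C) is quenched on carbon with PhSeCl to the bis(6-phenylselanyl) enone F9. This is a mixture of diastereomers whose new stereocentres vanish in the next operation.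
   - H2O2 and pyridine in CH2Cl2 at 0 °C oxidise selenium; elimination toward C5 and tautomerisation give 9.

**Further compounds**
F1 | step 7 | 3,5-bis(4-methoxybenzyloxy)phenol | COc1ccc(COc2cc(O)cc(OCc3ccc(OC)cc3)c2)cc1
F2 | step 7 | 2-bromo-3,5-bis(4-methoxybenzyloxy)phenol | COc1ccc(COc2cc(O)c(Br)c(OCc3ccc(OC)cc3)c2)cc1
F3 | step 7 | [2-bromo-3,5-bis(4-methoxybenzyloxy)phenoxy]triisopropylsilane | COc1ccc(COc2cc(O[Si](C(C)C)(C(C)C)C(C)C)c(Br)c(OCc3ccc(OC)cc3)c2)cc1
F4 | step 7 | 2-[2-(triisopropylsilyloxy)-4,6-bis(4-methoxybenzyloxy)phenyl]-4,4,5,5-tetramethyl-1,3,2-dioxaborolane | COc1ccc(COc2cc(O[Si](C(C)C)(C(C)C)C(C)C)c(B3OC(C)(C)C(C)(C)O3)c(OCc3ccc(OC)cc3)c2)cc1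
F5 | step 3 | 2-diazocyclohexane-1,3-dione | [N-]=[N+]=C1C(=O)CCCC1=O
F6 | step 3 | 2-[2,4,6-tris(4-methoxybenzyloxy)phenyl]cyclohexane-1,3-dione (enol form) | COc1ccc(COc2cc(OCc3ccc(OC)cc3)c(C3=C(O)CCCC3=O)c(OCc3ccc(OC)cc3)c2)cc1
F7 | step 3 | 3-(4-methoxybenzyloxy)-2-[2,4,6-tris(4-methoxybenzyloxy)phenyl]cyclohex-2-en-1-one | COc1ccc(COc2cc(OCc3ccc(OC)cc3)c(C3=C(OCc4ccc(OC)cc4)CCCC3=O)c(OCc3ccc(OC)cc3)c2)cc1
F8 | step 3 | ring B tris-PMB ether bearing one PMB enol ether ring and one free dione ring (enol form) | COc1ccc(COc2cc(OCc3ccc(OC)cc3)c(C3=C(OCc4ccc(OC)cc4)CCCC3=O)c(OCc3ccc(OC)cc3)c2C2=C(O)CCCC2=O)cc1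
F9 | step 5 | bis(6-phenylselanyl) derivative of 7 (mixture of diastereomers) | COc1ccc(COc2cc(OCc3ccc(OC)cc3)c(C3=C(OCc4ccc(OC)cc4)CCC([Se]c4ccccc4)C3=O)c(OCc3ccc(OC)cc3)c2C2=C(OCc3ccc(OC)cc3)CCC([Se]c3ccccc3)C2=O)cc1
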